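Its constants belong to no real substance.

The clock comes first.

    spent carrier + salt in the second phase ⇌ fresh carrier + spent salt in the second phase (K1 = 0.76, k1 = 2.9 M⁻¹ s⁻¹)
    starting material + fresh carrier → target + spent carrier (k2 = 0.74 M⁻¹ s⁻¹)
    2 starting material → homo dimer (k3 = 0.10 M⁻¹ s⁻¹)

starting material 0.43 M; salt in the second phase 0.452 M; spent carrier 34 mM; volume of the second phase over the first 2.0

- percentages count the starting material that a species holds: one homo dimer counts as two
- a doubled species enters its step squared and goes two at a time
- in the second phase: salt in the second phase, spent salt in the second phase; everything else is in the first
- charges count per volume of the first phase; a concentration in a rate is the amount of a species over the volume of its own phase; every rate counts per litre of the first phase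
- charge of starting material (flask): 0.43 M

- apparent order in salt in the second phase when 10 % of the starting material are converted (percent change of the rate of making target for one percent more salt in the second phase charged)
- apparent order in spent carrier when 10 % of the starting material are converted (percent change of the rate of making target for one percent more spent carrier charged)

How soon does this flask reach the conversion asked about? Starting material is lost faster to homo dimer than to target, even with the whole carrier charge fresh. My reckoning therefore counts dimer formation by itself, and the second-order law gives 1.29 s.

How far has the fresh carrier come by then? None is charged. Spent carrier turns into it at a pseudo-first-order rate of 0.655 s⁻¹, with the salt taken at its concentration in its own phase. Fresh carrier goes on to target at 0.318 s⁻¹. Leaving out the reverse step, the two add to a relaxation rate of 0.974 s⁻¹.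

The product of that rate and the time of looking is the carrier age, the number of relaxation times elapsed when the rate is read. In this flask it is 1.26, so in this reckoning the fresh carrier is still rising: its level is the carrier charge, times the forward rate over the relaxation rate, times the fraction 0.716 of the way covered.

What orders follow? Differentiating the logarithm of that level, with the time of looking held, gives 0.663 in salt. The level is proportional to the carrier charge, which gives 1.00 in spent carrier.

The forecast gave 0.66 in salt and 0.91 in spent carrier, the second lower than my figure, holding that the fresh carrier “has not reached its quasi-steady level”. The simulation gives 0.65 in salt and 0.93 in spent carrier, at 1.19 s.

At that time the carrier age of this flask is 1.16. Without dimer formation, this flask has to reach the conversion through target, and my reckoning with the steady level of fresh carrier puts that at about 7.25 s. The carrier age reckoned for that case is 7.06, older than the real one, and the steady term, with the reverse step left out, gives a salt order of 0.326. Dimer formation is the largest single effect on this order: the run without it gives 0.44, against 0.65 with it.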